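**Plan**
- Retrosynthesis: the two phenol hydrogens are replaced by benzyl groups. Then C4–phenyl is cut (conjugate addition to a coumarin), then O1–C8a (oxidative C–H lactonisation of a cinnamic acid), then C4–C4a (Heck), then C8–C(=O) (Friedel–Crafts).
- Forward: ring A is bought as 4-bromoresorcinol and the 3-(4-methoxyphenyl)propanoyl chain goes on first. Acrylic acid is joined at the bromine-bearing carbon (future C4a), ring B (the pyranone) closes at O1–C8a, phenyl is added to C4, and hydrogenolysis ends the route.
- Enabling feature: without O1, ring A is only a 4,6-disubstituted resorcinol, whose pattern follows from ortho/para direction. Of the two carbons ortho to C4a, C5 carries oxygen and only C8a carries hydrogen, so a carboxyl oxygen held cis on a C3=C4 double bond can bond nowhere else.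
- The closure copies the oxidative-cyclisation hypothesis of coumarin biosynthesis. It brings in the third oxygen of the phloroglucinol ring already acylated and next to the C8 ketone, which settles 8-acyl against 6-acyl.
- Helpers: the C3=C4 double bond is used up by the phenyl addition, and the two benzyl groups are removed last.
- Stereochemistry: C4 is the only stereocentre. It is set as S by catalyst control ((S)-Segphos on rhodium) in the phenyl addition, and no later step touches it.

Key step: step 4

Assumption: the sense of induction known for Segphos with the parent coumarins (R ligand gives R product, same CIP order at C4) is taken to hold for 8. If it is reversed, the other ligand enantiomer is used.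

Step 1
Reactants: 1 4-bromoresorcinol; 2 3-(4-methoxyphenyl)propanoic acid
Product: 3 1-(5-bromo-2,4-dihydroxyphenyl)-3-(4-methoxyphenyl)propan-1-one
Conditions: BF3·OEt2 (solvent and promoter), 85 °C; then aq. NaOAc
Reagents that add atoms: none
Why: Friedel–Crafts (Nencki-type) acylation, in which BF3 activates acid 2 as an acyl cation equivalent that attacks C6 of 1, the only open carbon ortho to one hydroxyl and para to the other without lying between them, and chelation of the new ketone to the neighbouring hydroxyl deactivates the ring against a second acylation.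

Step 2
Reactants: 3 1-(5-bromo-2,4-dihydroxyphenyl)-3-(4-methoxyphenyl)propan-1-one
Product: 4 1-[2,4-bis(benzyloxy)-5-bromophenyl]-3-(4-methoxyphenyl)propan-1-one
Conditions: BnBr, K2CO3, DMF, 70 °C
Reagents that add atoms: benzyl bromide, BrCc1ccccc1
Why: Double Williamson ether synthesis, in which carbonate in warm DMF deprotonates both phenols (the hydrogen-bonded one included) but not the ketone alpha-carbon, and the benzyl group on the future O5 later bars both the ordinary lactonisation and one of the two ortho carbons.

Step 3
Reactants: 4 1-[2,4-bis(benzyloxy)-5-bromophenyl]-3-(4-methoxyphenyl)propan-1-one; 5 acrylic acid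
Product: 6 (E)-3-{2,4-bis(benzyloxy)-5-[3-(4-methoxyphenyl)propanoyl]phenyl}prop-2-enoic acid
Conditions: Pd(OAc)2 (5 mol %), P(o-tol)3 (10 mol %), Et3N, DMF, 110 °C; then aq. HCl
Reagents that add atoms: none
Why: Mizoroki–Heck reaction, in which zerovalent palladium inserts into the C–Br bond, the aryl group adds to the terminal carbon of acrylate and syn beta-hydride elimination gives the E-cinnamic acid, while the ketone and the ethers are inert to Et3N at this temperature.

Step 4
Reactants: 6 (E)-3-{2,4-bis(benzyloxy)-5-[3-(4-methoxyphenyl)propanoyl]phenyl}prop-2-enoic acid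
Product: 8 5,7-bis(benzyloxy)-8-[3-(4-methoxyphenyl)propanoyl]-2H-chromen-2-one, via Z-cinnamic acid 7 (not isolated)
Conditions: (−)-riboflavin (5 mol %), O2 (1 atm), MeCN/MeOH 1:1, 402 nm LED, rt
Reagents that add atoms: none
Why: Excited riboflavin first passes triplet energy to the planar E-acid 6, and because the Z-acid 7 is twisted out of conjugation by allylic strain against the C5 benzyloxy group it is not re-excited, so the carboxyl group ends up held over ring A. A second excited flavin then removes one electron and the acid proton from 7, the cinnamoyloxy radical bonds through its oxygen to C8a, and the cyclohexadienyl radical so formed (spin on C4a, C6 and C8, the last next to the ketone) hands its hydrogen to the flavin semiquinone, which O2 reoxidises to give H2O2. The closest known reaction type is the flavin-photocatalysed isomerisation and oxidative cyclisation of beta-substituted cinnamic acids to 4-substituted coumarins, which is itself modelled on the oxidative-cyclisation hypothesis of coumarin biosynthesis. Ring B closes as a six-membered ring by ortho attack on the arene (Ar2-6, formally 6-endo-trig on C4a=C8a), whereas five-membered ipso closure at C4a (Ar1-5) is reversible and has no hydrogen to lose, and no stereocentre is formed. The step needs site selectivity between the two carbons ortho to C4a and chemoselectivity against decarboxylation: C5 is blocked by its benzyloxy group so that only C8a carries hydrogen, and a carboxyl radical on an sp2 carbon loses CO2 slowly, which is why the ring is closed at the cinnamic and not at the dihydrocinnamic oxidation level. In one event the third oxygen of the phloroglucinol ring A arrives already acylated and next to C8, which settles the 8-acyl against 6-acyl question that lactonisation of a free acylphloroglucinol leaves open.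

Step 5
Reactants: 8 5,7-bis(benzyloxy)-8-[3-(4-methoxyphenyl)propanoyl]-2H-chromen-2-one; 9 phenylboronic acid (excess)
Product: 10 (4S)-5,7-bis(benzyloxy)-8-[3-(4-methoxyphenyl)propanoyl]-4-phenyl-3,4-dihydro-2H-chromen-2-one
Conditions: Rh(acac)(C2H4)2 (3 mol %), (S)-Segphos (3.3 mol %), 1,4-dioxane/H2O 10:1, 60 °C
Reagents that add atoms: none
Why: Hayashi–Miyaura asymmetric 1,4-addition, in which the phenyl-rhodium species bound to (S)-Segphos inserts the coumarin C3=C4 bond on one face and water protonates the rhodium enolate, so the ligand sets C4 as S, while the C8 ketone with its two ortho substituents is too hindered for 1,2-addition and the base-free medium spares the lactone.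

Step 6
Reactants: 10 (4S)-5,7-bis(benzyloxy)-8-[3-(4-methoxyphenyl)propanoyl]-4-phenyl-3,4-dihydro-2H-chromen-2-one
Product: 11 (4S)-5,7-dihydroxy-8-[3-(4-methoxyphenyl)propanoyl]-4-phenyl-3,4-dihydro-2H-chromen-2-one (CNP0240692.1)
Conditions: H2 (1 atm), Pd/C (10 wt %), EtOAc, rt
Reagents that add atoms: none
Why: Catalytic hydrogenolysis of the two aryl benzyl ethers under neutral, aprotic conditions, which leaves the hydrogen-bonded aryl ketone, the O1–C2 ester bond and the all-carbon benzylic stereocentre C4 untouched and offers no acid, base or alcohol that could move the lactone from O1 to the freed O5.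

**Compound list**
1 | 4-bromoresorcinol (4-bromobenzene-1,3-diol) | Oc1ccc(Br)c(O)c1 | starting material
2 | 3-(4-methoxyphenyl)propanoic acid | COc1ccc(CCC(=O)O)cc1 | starting material
3 | 1-(5-bromo-2,4-dihydroxyphenyl)-3-(4-methoxyphenyl)propan-1-one | COc1ccc(CCC(=O)c2cc(Br)c(O)cc2O)cc1 | intermediate
4 | 1-[2,4-bis(benzyloxy)-5-bromophenyl]-3-(4-methoxyphenyl)propan-1-one | COc1ccc(CCC(=O)c2cc(Br)c(OCc3ccccc3)cc2OCc2ccccc2)cc1 | intermediate
5 | acrylic acid | C=CC(=O)O | starting material
6 | (E)-3-{2,4-bis(benzyloxy)-5-[3-(4-methoxyphenyl)propanoyl]phenyl}prop-2-enoic acid | COc1ccc(CCC(=O)c2cc(/C=C/C(=O)O)c(OCc3ccccc3)cc2OCc2ccccc2)cc1 | intermediate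
7 | (Z)-3-{2,4-bis(benzyloxy)-5-[3-(4-methoxyphenyl)propanoyl]phenyl}prop-2-enoic acid | COc1ccc(CCC(=O)c2cc(/C=C\C(=O)O)c(OCc3ccccc3)cc2OCc2ccccc2)cc1 | intermediate
8 | 5,7-bis(benzyloxy)-8-[3-(4-methoxyphenyl)propanoyl]-2H-chromen-2-one | COc1ccc(CCC(=O)c2c(OCc3ccccc3)cc(OCc3ccccc3)c3ccc(=O)oc23)cc1 | intermediate
9 | phenylboronic acid | OB(O)c1ccccc1 | starting material
10 | (4S)-5,7-bis(benzyloxy)-8-[3-(4-methoxyphenyl)propanoyl]-4-phenyl-3,4-dihydro-2H-chromen-2-one | COc1ccc(CCC(=O)c2c(OCc3ccccc3)cc(OCc3ccccc3)c3c2OC(=O)C[C@H]3c2ccccc2)cc1 | intermediate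
11 | (4S)-5,7-dihydroxy-8-[3-(4-methoxyphenyl)propanoyl]-4-phenyl-3,4-dihydro-2H-chromen-2-one | COc1ccc(CCC(=O)c2c(O)cc(O)c3c2OC(=O)C[C@H]3c2ccccc2)cc1 | target

Total step count: 6. Longest linear sequence: 6 steps (from 1 or 2 to 11).

**Steps most likely to fail**

Step 4. The ring may fail to close for several reasons:
- The excited flavin may spend itself in reversible electron transfer with the anisyl ring or oxidise its benzylic position.
- The carboxyl radical may abstract hydrogen from the C5 benzyloxy methylene, or add at the oxygen-bearing ortho carbon.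
- The E/Z photoequilibrium of a beta-unsubstituted cinnamic acid may supply too little Z-acid.

The fallback sets out from 2 and comes back at 8. It gives up the C–H closure and buys the lactone ring. Acid 2 is turned with SOCl2 into 3-(4-methoxyphenyl)propanoyl chloride F1. This acylates purchased 5,7-dihydroxycoumarin F2 under Friedel–Crafts conditions (AlCl3, 1,2-dichloroethane/nitrobenzene, 70 °C). The product should be mainly 5,7-dihydroxy-8-[3-(4-methoxyphenyl)propanoyl]-2H-chromen-2-one F3, and any acylation at C6 is dealt with by chromatography. Double benzylation (BnBr, K2CO3, DMF) then gives 8.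

Step 5. Insertion of the phenyl-rhodium species may be slow, because the coumarin is made electron-rich by two alkoxy groups and is shielded at C4 by the peri C5 benzyloxy group. Protodeboronation of 9 could then overtake the addition.

The fallback sets out from 8 and 9 and comes back at 10. It separates C–C bond formation from stereocontrol.
- An oxidative Heck arylation (Pd(OAc)2, 1,10-phenanthroline, O2, DMF, 80 °C) is used first, because a divalent palladium aryl inserts more readily into donor-substituted alkenes. It should give 5,7-bis(benzyloxy)-8-[3-(4-methoxyphenyl)propanoyl]-4-phenyl-2H-chromen-2-one F4.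
- NaOH in MeOH opens the lactone to the ring-opened disodium (Z)-cinnamate F5.
- Asymmetric hydrogenation directed by the carboxylate (H2, [Rh(cod)Cl]2 with the Chiraphos enantiomer that delivers S, MeOH) gives the disodium (S)-3,3-diarylpropanoate F6.
- Acidification with HCl relactonises onto the only free phenol oxygen, O1, to give 10.

Step 1. Acid-promoted loss or migration of bromine from the strongly activated ring may occur, or the reaction may stop at the aryl ester stage.

The fallback sets out from 2 and comes back at 3. It reverses the order of acylation and halogenation. Purchased resorcinol F7 is acylated with 2 (BF3·OEt2, 85 °C) to 1-(2,4-dihydroxyphenyl)-3-(4-methoxyphenyl)propan-1-one F8. This is then brominated with NBS (MeCN, 0 °C) at C5, the unhindered carbon para to the chelated hydroxyl and ortho to the free one, to give 3.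

**Further compounds**
F1 | step 4 | 3-(4-methoxyphenyl)propanoyl chloride | COc1ccc(CCC(=O)Cl)cc1
F2 | step 4 | 5,7-dihydroxycoumarin (purchased) | O=c1ccc2c(O)cc(O)cc2o1
F3 | step 4 | 5,7-dihydroxy-8-[3-(4-methoxyphenyl)propanoyl]-2H-chromen-2-one | COc1ccc(CCC(=O)c2c(O)cc(O)c3ccc(=O)oc23)cc1
F4 | step 5 | 5,7-bis(benzyloxy)-8-[3-(4-methoxyphenyl)propanoyl]-4-phenyl-2H-chromen-2-one | COc1ccc(CCC(=O)c2c(OCc3ccccc3)cc(OCc3ccccc3)c3c(-c4ccccc4)cc(=O)oc23)cc1
F5 | step 5 | disodium (Z)-3-{4,6-bis(benzyloxy)-3-[3-(4-methoxyphenyl)propanoyl]-2-oxidophenyl}-3-phenylprop-2-enoate | [Na+].[Na+].COc1ccc(CCC(=O)c2c(OCc3ccccc3)cc(OCc3ccccc3)c(/C(=C\C(=O)[O-])c3ccccc3)c2[O-])cc1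
F6 | step 5 | disodium (S)-3-{4,6-bis(benzyloxy)-3-[3-(4-methoxyphenyl)propanoyl]-2-oxidophenyl}-3-phenylpropanoate | [Na+].[Na+].COc1ccc(CCC(=O)c2c(OCc3ccccc3)cc(OCc3ccccc3)c([C@@H](CC(=O)[O-])c3ccccc3)c2[O-])cc1
F7 | step 1 | resorcinol (purchased) | Oc1cccc(O)c1
F8 | step 1 | 1-(2,4-dihydroxyphenyl)-3-(4-methoxyphenyl)propan-1-one | COc1ccc(CCC(=O)c2ccc(O)cc2O)cc1
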